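- At 40 h you read a flask that has had time to finish. The dusk run reads free substrate at 0.9 % at 5.00 h and 1.6 % at 8.00 h, each with a scatter of 1 percentage point, and 40 h is 5.00 times that last time. So I reckon each flask by its end yield.

| setting | dusk | ash | cedar | elm | larch | alder | oak |
|---|---|---|---|---|---|---|---|
| substrate | 2.2 M | 3.0 M | 0.60 M | 1.0 M | 1.2 M | 2.0 M | 0.50 M |
| remark | run made earlier |  |  |  |  |  |  |
| time |  | 40 h | 40 h | 40 h | 40 h | 40 h | 40 h |

dusk run (percent of the substrate charged)

| time / h | ring / % | substrate / % |
|---|---|---|
| 0.667 | 25.1 | 27.6 |
| 1.00 | 32.0 | 18.7 |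
| 1.33 | 35.4 | 12.0 |
| 2.50 | 42.9 | 4.9 |
| 3.00 | 43.2 | 4.8 |
| 5.00 | 48.8 | 0.9 |
| 8.00 | 50.7 | 1.6 |

(standard deviation of a reading: 1 percentage point)

- a reading or a percentage of ring counts all its forms, free or not
- a reading of substrate is of its free form alone

- ranking by amount of ring, in percent of the substrate charged, from high to low, at 40 h (ash / cedar / elm / larch / alder / oak)
- the amount of ring, in percent of the substrate charged of the flask you put first, at 40 h
- the amount of ring, in percent of the substrate charged of the flask you put last, at 40 h

- Follow one substrate molecule. In the dusk run, 34.7 % of the substrate lost by 0.667 h appears as ring. Between 0.667 h and 1.33 h the share is 66.0 %.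
- So ring gains as free substrate thins. I read this as ring closure needing one molecule and the loss needing a partner.
- The selectivity at this fork is then φ = K/(K+c), with c the free substrate. K is the even-odds concentration, where a molecule is as likely to become ring as to be lost.
- First way: the window's mean c is 0.436 M and its odds are 1.94. Their product gives K = 0.847 M, rough because it rests on differences of readings.
- Second way: summing φ from the charge C down to nothing gives Y = (K/C) ln((K+C)/K). For dusk that is 49.3 %. The reading at 8.00 h, unused in K, is 50.7 %, so they differ by 1.4 points against a scatter of 1 point.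
- They part early. Run down to the substrate read at 0.667 h, the sum gives 28.5 % ring, but 25.1 % is read. The substrate reading is the suspect: it counts the free form and no other, so missing substrate need not have passed the fork. The end point of Y does not use that reading, but K does, so any bias in it carries into every Y.
- Y falls as C rises, so I rank by charge. Oak has the lowest and gets 78.6 %. Ash has the highest and gets 42.7 %.
- The forecast gives oak > cedar > elm > larch > alder > ash, with 79 % first and 44 % last, the last above my ash figure: “All flasks should be finished by 40 h, so dilution decides the order.”
- The flasks give oak > cedar > elm > larch > alder > ash, with oak at 78.2 % and ash at 45.0 %, against my 78.6 % and 42.7 %.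

    substrate + ring → side product (k = 3.20 × 10⁻⁵ M⁻¹ s⁻¹)
    2 substrate → open dimer (k = 1.10 × 10⁻⁴ M⁻¹ s⁻¹)
    substrate → ring (k = 2.20 × 10⁻⁴ s⁻¹)
    substrate ⇌ dormant form (K = 1.00, k = 1.10 × 10⁻⁵ s⁻¹)
    substrate + ring ⇌ idle adduct, settled at all times (K = 1.00 M⁻¹)

- Ash holds 47.1 % of its charge as open dimer at 40.0 h, beside 45.0 % ring.
- Now take a neighbour flask, oak's recipe with 0.12 M substrate. Its starting odds K/c are 7.06, and Y gives 93.5 %; that neighbour flask holds 92.3 % ring.

The readings were generated by integration for substances that don't exist; scatter was added.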